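**Retrosynthetic overview**
1. Target gibberellin ← fluoride deprotection ← ring A closed by ring-closing metathesis (C1=C2); the key C3–C4 bond comes from an intermolecular aldol of the C4 lactone enolate with acrolein.
2. 19,10-Lactone (C4–C5) ← intramolecular Michael addition of a C10 propanoate to a C5=C6 enoate; C10 carbinol ← vinyl addition to a ring B 10-oxo-enoate.
3. Ring D (C13–C16) ← SmI2 pinacol coupling of a 13-keto-16-aldehyde, then oxidation and methylenation; 12-OH is set earlier by hydride reduction on the cis-hydrindane.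
4. cis-Hydrindane (rings B/C, quaternary C8) ← Hajos–Parrish sequence: intermolecular Michael addition of a 2-substituted cyclopentane-1,3-dione to methyl vinyl ketone, then (S)-proline aldol.
5. Ring order: B/C hydrindane → ring B enoate → lactone → ring D → ring A.

Assumption: all intermediates carry gibberellin atom numbers (ring B = C5, C6, C8, C9, C10; ring C = C8, C9, C11–C14; C8 side chain = C15, C16), and C4 is left undefined in the SMILES of 23–29 because it is an epimer mixture that is planarised in step 25.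

Abbreviations: TES = triethylsilyl, TBS = tert-butyldimethylsilyl, TMSE = 2-(trimethylsilyl)ethyl, Piv = pivaloyl.

**Route**

Step 1
Reactants: 1 cyclopentane-1,3-dione; 2 (benzyloxy)acetaldehyde
Product: 4 2-[2-(benzyloxy)ethyl]cyclopentane-1,3-dione, via alkylidene dione 3 (not isolated)
Conditions: Hantzsch ester (diethyl 2,6-dimethyl-1,4-dihydropyridine-3,5-dicarboxylate, 1.0 equiv), L-proline (10 mol %), CH2Cl2, rt
Reagents that add atoms: none
Why: Knoevenagel condensation followed by organocatalytic transfer hydrogenation (three-component reductive alkylation) gives clean C-alkylation of the dione without O-alkylation.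

Step 2
Reactants: 4 2-[2-(benzyloxy)ethyl]cyclopentane-1,3-dione; 5 methyl vinyl ketone
Product: 6 2-[2-(benzyloxy)ethyl]-2-(3-oxobutyl)cyclopentane-1,3-dione
Conditions: Et3N (5 mol %), CH2Cl2, rt
Reagents that add atoms: none
Why: Intermolecular Michael addition of the acidic 1,3-dione to the enone joins the two fragments and creates the future quaternary C8 (C8–C14 bond).

Step 3
Reactants: 6 2-[2-(benzyloxy)ethyl]-2-(3-oxobutyl)cyclopentane-1,3-dione
Product: 8 (R)-7a-[2-(benzyloxy)ethyl]-2,3,7,7a-tetrahydro-1H-indene-1,5(6H)-dione, via cis-ketol 7 (not isolated)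
Conditions: (S)-proline (30 mol %), DMF, rt; then H2SO4 (cat.), DMF, 95 °C
Reagents that add atoms: none
Why: The Hajos–Parrish proline-catalysed enamine aldol desymmetrises the dione and, after dehydration, fixes C8 in the spatial sense of the (S)-Hajos–Parrish ketone (formally R here because the side chain outranks the ring CH2).

Step 4
Reactants: 8 enedione
Product: 9 16-O-benzyl 6-hydroxy-9(11)-en-12-one (6-OH cis to the C8 side chain)
Conditions: NaBH4 (0.3 equiv), EtOH, −20 °C
Reagents that add atoms: none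
Why: Chemoselective borohydride reduction of the saturated cyclopentanone over the enone, hydride arriving anti to the side chain; the alcohol is only a temporary mask for C6.

Step 5
Reactants: 9 6-hydroxy enone
Product: 10 6-O-pivaloyl 16-O-benzyl 9(11)-en-12-one
Conditions: t-BuCOCl, pyridine, DMAP (cat.), CH2Cl2, 0 °C → rt
Reagents that add atoms: pivaloyl chloride CC(C)(C)C(=O)Cl
Why: Acylation; the pivalate has no α-hydrogens and survives the strong base of step 6.

Step 6
Reactants: 10 6-pivalate enone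
Product: 11 13-hydroxy 6-O-pivaloyl 16-O-benzyl 9(11)-en-12-one (13-OH trans to the C8 side chain)
Conditions: KN(SiMe3)2, THF, −78 °C; 3-phenyl-2-(phenylsulfonyl)oxaziridine; AcOH
Reagents that add atoms: 3-phenyl-2-(phenylsulfonyl)oxaziridine O=S(=O)(N1OC1c1ccccc1)c1ccccc1
Why: Kinetic α′-deprotonation of the enone and Davis oxaziridine hydroxylation of the enolate on the face anti to the pseudo-axial side chain places oxygen on C13.

Step 7
Reactants: 11 13-hydroxy enone
Product: 12 cis-hydrindan-12-one 13,16-diol 6-pivalate (H-9 cis to the C8 side chain)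
Conditions: H2 (1 atm), Pd/C (10 %), EtOAc–EtOH, rt
Reagents that add atoms: none
Why: Heterogeneous hydrogenation of Hajos–Parrish-type enones delivers hydrogen to C9 on the side-chain face (cis-hydrindane), and the same conditions hydrogenolyse the benzyl ether; any trans isomer is removed by chromatography.

Step 8
Reactants: 12 keto diol
Product: 13 13,16-bis-O-TES cis-hydrindan-12-one 6-pivalate
Conditions: Et3SiCl, imidazole, DMF, 0 °C → rt
Reagents that add atoms: chlorotriethylsilane CC[Si](Cl)(CC)CC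
Why: Silyl ether formation on the primary and the α-keto secondary hydroxyl gives groups that can later be removed together in the presence of TBS.

Step 9
Reactants: 13 bis-TES ketone
Product: 14 12-alcohol (12-OH cis to 13-O and trans to the C8 side chain)
Conditions: LiBH(s-Bu)3, THF, −78 °C; AcOH
Reagents that add atoms: none
Why: Steric-approach-controlled hydride reduction: the bulky borohydride attacks C12 equatorially, anti to the neighbouring 13-OSiEt3, which gives the axial 12-alcohol with the 12-configuration of the target.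

Step 10
Reactants: 14 12-alcohol
Product: 15 12-O-TBS 13,16-bis-O-TES 6-pivalate
Conditions: t-BuMe2SiOTf, 2,6-lutidine, CH2Cl2, 0 °C
Reagents that add atoms: tert-butyldimethylsilyl triflate CC(C)(C)[Si](C)(C)OS(=O)(=O)C(F)(F)F
Why: Silylation of the hindered secondary alcohol with the silyl triflate gives a group that outlasts the TES ethers.

Step 11
Reactants: 15 tris-silyl pivalate
Product: 16 6-alcohol
Conditions: i-Bu2AlH, CH2Cl2, −78 °C; aq. potassium sodium tartrate
Reagents that add atoms: none
Why: Reductive ester cleavage; the molecule contains no other carbonyl group and silyl ethers are inert.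

Step 12
Reactants: 16 6-alcohol
Product: 17 6-ketone
Conditions: Dess–Martin periodinane, pyridine, CH2Cl2, rt
Reagents that add atoms: none
Why: Dess–Martin oxidation returns the ring B ketone under non-acidic conditions tolerated by the TES ethers.

Step 13
Reactants: 17 6-ketone
Product: 18 5-en-6-yl triflate
Conditions: KN(SiMe3)2, THF, −78 °C; PhNTf2, −78 → 0 °C; AcOH
Reagents that add atoms: N-phenylbis(trifluoromethanesulfonimide) O=S(=O)(N(c1ccccc1)S(=O)(=O)C(F)(F)F)C(F)(F)F
Why: Enol triflate formation; enolisation is possible only toward C5 because C8 is quaternary.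

Step 14
Reactants: 18 enol triflate
Product: 19 TMSE 5-ene-6-carboxylate (C7 ester)
Conditions: Pd(OAc)2 (5 mol %), PPh3 (10 mol %), CO (1 atm), Me3SiCH2CH2OH, Et3N, DMF, 60 °C
Reagents that add atoms: carbon monoxide [C-]#[O+]; 2-(trimethylsilyl)ethanol C[Si](C)(C)CCO
Why: Palladium-catalysed alkoxycarbonylation of a hindered ring enol triflate (as with steroid ring D triflates) installs C7 as a fluoride-cleavable ester.

Step 15
Reactants: 19 TMSE enoate
Product: 20 10-oxo-5-ene-6-carboxylate
Conditions: CrO3, 3,5-dimethylpyrazole, CH2Cl2, −20 °C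
Reagents that add atoms: chromium trioxide O=[Cr](=O)=O
Why: Allylic (γ) oxidation of the enoate; C10 is the only allylic CH2, and the cis ring fusion at the now enolisable C9 is the thermodynamically favoured one.

Step 16
Reactants: 20 10-oxo enoate
Product: 21 10-vinyl-10-ol (vinyl cis to H-9)
Conditions: CeCl3, CH2=CHMgBr, THF, −78 °C; AcOH
Reagents that add atoms: vinylmagnesium bromide C=C[Mg]Br
Why: Organocerium 1,2-addition to the enone carbonyl avoids enolisation and conjugate addition; attack on the convex face of the cis-hydrindane (anti to C11) sets C10.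

Step 17
Reactants: 21 tertiary alcohol
Product: 22 10-propanoate
Conditions: LiN(SiMe3)2, THF, −78 °C; EtCOCl, −78 → 0 °C
Reagents that add atoms: propanoyl chloride CCC(=O)Cl
Why: O-acylation of the preformed lithium alkoxide overcomes the low reactivity of the hindered tertiary allylic alcohol.

Step 18
Reactants: 22 10-propanoate
Product: 23 tricyclic 19,10-lactone (C4 cis to the lactone oxygen; H-5 cis to the C10 vinyl; C7 ester trans to C4)
Conditions: KN(SiMe3)2, THF, −78 → 0 °C; then t-BuOH, rt; AcOH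
Reagents that add atoms: none
Why: Intramolecular Michael addition of the propanoate enolate to C5 forms the C4–C5 bond and a necessarily cis-fused γ-lactone on the face of the C10 oxygen, which leaves H-5 on the vinyl face; equilibration puts the C7 ester trans to C4 (natural C6).

Step 19
Reactants: 23 lactone
Product: 24 lactone 13,16-diol
Conditions: HF·pyridine, pyridine, THF, 0 °C
Reagents that add atoms: none
Why: Selective desilylation; TES ethers are cleaved much faster than the TBS ether, and the TMSE ester is stable to acidic fluoride.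

Step 20
Reactants: 24 diol
Product: 25 13-oxo-16-al
Conditions: Dess–Martin periodinane, pyridine, CH2Cl2, rt
Reagents that add atoms: none
Why: Double Dess–Martin oxidation of the primary and secondary alcohols; the crude keto aldehyde is used at once to protect the α-silyloxy centre C12.

Step 21
Reactants: 25 keto aldehyde
Product: 26 tetracyclic 13,16-diol (ring D closed; 16-OH cis to 13-OH)
Conditions: SmI2, t-BuOH, THF, −78 °C
Reagents that add atoms: none
Why: Intramolecular pinacol (ketyl–carbonyl) coupling; the axial C15–C16 chain can reach C13 only from its own face, which fixes C13 and builds the bicyclo[3.2.1]octane.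

Step 22
Reactants: 26 diol
Product: 27 16-oxo-13-ol (17-nor ketone)
Conditions: Dess–Martin periodinane, pyridine, CH2Cl2, 0 °C → rt
Reagents that add atoms: none
Why: Oxidation of the secondary alcohol only; the tertiary 13-OH cannot be oxidised.

Step 23
Reactants: 27 nor ketone
Product: 28 16-methylene-13-ol
Conditions: Zn, CH2Br2, TiCl4, THF–CH2Cl2, 0 °C → rt
Reagents that add atoms: dibromomethane BrCBr
Why: Lombardo methylenation is non-basic, so the α-ketol does not undergo acyloin rearrangement and the esters are untouched.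

Step 24
Reactants: 28 tertiary alcohol
Product: 29 13-O-TES ether
Conditions: Et3SiOTf, 2,6-lutidine, CH2Cl2, −40 → 0 °C
Reagents that add atoms: triethylsilyl triflate CC[Si](CC)(CC)OS(=O)(=O)C(F)(F)F
Why: Silylation with the silyl triflate caps the bridgehead tertiary alcohol so that exactly one equivalent of base is consumed in step 25.

Step 25
Reactants: 29 lactone; 30 acrolein
Product: 31 aldol adduct (C4 quaternary; 1-hydroxyprop-2-enyl group cis to the C10 vinyl; 3-OH syn to the C4 methyl)
Conditions: LiN(i-Pr)2 (1.1 equiv), THF, −78 °C; acrolein, −78 °C; AcOH at −78 °C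
Reagents that add atoms: none
Why: Intermolecular aldol addition forms the C3–C4 bond: the lactone C4–H is more acidic and far less hindered than C6–H, acrolein adds 1,2 on the convex face of the bicyclic enolate (cis to the vinyl group), and the Zimmerman–Traxler chair (methyl cis to O–Li) gives methyl syn to hydroxyl, the natural C3 configuration.

Step 26
Reactants: 31 aldol adduct
Product: 32 12-O-TBS 13-O-TES TMSE ester of the target gibberellin
Conditions: second-generation Grubbs catalyst RuCl2(=CHPh)(PCy3)(H2IMes) (5 mol %), CH2Cl2, 40 °C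
Reagents that add atoms: none
Why: Ring-closing metathesis of the two cis-disposed monosubstituted vinyl groups closes ring A as a cis-cyclohexene; the hindered 1,1-disubstituted C16 methylene does not take part.

Step 27
Reactants: 32 protected gibberellin
Product: 33 TMSE ester of the target gibberellin
Conditions: HF·pyridine, THF, 0 °C → rt
Reagents that add atoms: none
Why: Acidic fluoride desilylation removes both silyl ethers without exposing the base-sensitive ring A hydroxy-lactone to basic conditions.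

Step 28
Reactants: 33 TMSE ester of the target gibberellin
Product: 34 target gibberellin (12-hydroxygibberellic acid, 12-OH cis to 13-OH)
Conditions: Bu4NF, THF, 0 °C, 1 h; AcOH; extraction at pH 3
Reagents that add atoms: none
Why: Fluoride-induced fragmentation of the 2-(trimethylsilyl)ethyl ester frees the hindered C7 acid without hydrolysis, briefly and cold, so the allylic lactone and the 3-hydroxyl are not isomerised.

**Compound list**
1 | cyclopentane-1,3-dione | O=C1CCC(=O)C1 | starting material
2 | (benzyloxy)acetaldehyde | O=CCOCc1ccccc1 | starting material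
3 | 2-[2-(benzyloxy)ethylidene]cyclopentane-1,3-dione (not isolated) | O=C1CCC(=O)C1=CCOCc1ccccc1 | intermediate
4 | 2-[2-(benzyloxy)ethyl]cyclopentane-1,3-dione | O=C1CCC(=O)C1CCOCc1ccccc1 | intermediate
5 | methyl vinyl ketone | CC(=O)C=C | starting material
6 | 2-[2-(benzyloxy)ethyl]-2-(3-oxobutyl)cyclopentane-1,3-dione | CC(=O)CCC1(CCOCc2ccccc2)C(=O)CCC1=O | intermediate
7 | cis-ketol: 3a-hydroxy-7a-[2-(benzyloxy)ethyl]hexahydroindane-1,5-dione, OH cis to the side chain (not isolated) | c1ccccc1COCC[C@]23CCC(=O)C[C@@]2(O)CCC3=O | intermediate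
8 | (R)-7a-[2-(benzyloxy)ethyl]-2,3,7,7a-tetrahydro-1H-indene-1,5(6H)-dione | c1ccccc1COCC[C@]23CCC(=O)C=C2CCC3=O | intermediate
9 | 16-O-benzyl 6-hydroxy-9(11)-en-12-one, 6-OH cis to the C8 side chain | c1ccccc1COCC[C@]23CCC(=O)C=C2CC[C@@H]3O | intermediate
10 | 6-pivalate of 9 | c1ccccc1COCC[C@]23CCC(=O)C=C2CC[C@@H]3OC(=O)C(C)(C)C | intermediate
11 | 13-hydroxy enone 6-pivalate, 13-OH trans to the side chain | c1ccccc1COCC[C@]23C[C@@H](O)C(=O)C=C2CC[C@@H]3OC(=O)C(C)(C)C | intermediate
12 | cis-hydrindan-12-one 13,16-diol 6-pivalate, H-9 cis to the side chain | OCC[C@]23C[C@@H](O)C(=O)C[C@H]2CC[C@@H]3OC(=O)C(C)(C)C | intermediate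
13 | 13,16-bis-O-TES ether of 12 | CC[Si](CC)(CC)OCC[C@]23C[C@@H](O[Si](CC)(CC)CC)C(=O)C[C@H]2CC[C@@H]3OC(=O)C(C)(C)C | intermediate
14 | 12-alcohol, 12-OH cis to 13-O | CC[Si](CC)(CC)OCC[C@]23C[C@@H](O[Si](CC)(CC)CC)[C@@H](O)C[C@H]2CC[C@@H]3OC(=O)C(C)(C)C | intermediate
15 | 12-O-TBS 13,16-bis-O-TES 6-pivalate | CC[Si](CC)(CC)OCC[C@]23C[C@@H](O[Si](CC)(CC)CC)[C@@H](O[Si](C)(C)C(C)(C)C)C[C@H]2CC[C@@H]3OC(=O)C(C)(C)C | intermediate
16 | 6-alcohol | CC[Si](CC)(CC)OCC[C@]23C[C@@H](O[Si](CC)(CC)CC)[C@@H](O[Si](C)(C)C(C)(C)C)C[C@H]2CC[C@@H]3O | intermediate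
17 | 6-ketone | CC[Si](CC)(CC)OCC[C@]23C[C@@H](O[Si](CC)(CC)CC)[C@@H](O[Si](C)(C)C(C)(C)C)C[C@H]2CCC3=O | intermediate
18 | 5-en-6-yl triflate | CC[Si](CC)(CC)OCC[C@]23C[C@@H](O[Si](CC)(CC)CC)[C@@H](O[Si](C)(C)C(C)(C)C)C[C@H]2CC=C3OS(=O)(=O)C(F)(F)F | intermediate
19 | TMSE 5-ene-6-carboxylate | CC[Si](CC)(CC)OCC[C@]23C[C@@H](O[Si](CC)(CC)CC)[C@@H](O[Si](C)(C)C(C)(C)C)C[C@H]2CC=C3C(=O)OCC[Si](C)(C)C | intermediate
20 | 10-oxo-5-ene-6-carboxylate | CC[Si](CC)(CC)OCC[C@]23C[C@@H](O[Si](CC)(CC)CC)[C@@H](O[Si](C)(C)C(C)(C)C)C[C@H]2C(=O)C=C3C(=O)OCC[Si](C)(C)C | intermediate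
21 | 10-vinyl-10-ol, vinyl cis to H-9 | CC[Si](CC)(CC)OCC[C@]23C[C@@H](O[Si](CC)(CC)CC)[C@@H](O[Si](C)(C)C(C)(C)C)C[C@H]2[C@](O)(C=C)C=C3C(=O)OCC[Si](C)(C)C | intermediate
22 | 10-propanoate | CC[Si](CC)(CC)OCC[C@]23C[C@@H](O[Si](CC)(CC)CC)[C@@H](O[Si](C)(C)C(C)(C)C)C[C@H]2[C@](OC(=O)CC)(C=C)C=C3C(=O)OCC[Si](C)(C)C | intermediate
23 | tricyclic 19,10-lactone, lactone cis-fused to ring B, H-5 cis to the C10 vinyl (C4 epimers) | CC[Si](CC)(CC)OCC[C@]23C[C@@H](O[Si](CC)(CC)CC)[C@@H](O[Si](C)(C)C(C)(C)C)C[C@H]2[C@@]4(C=C)OC(=O)C(C)[C@H]4[C@@H]3C(=O)OCC[Si](C)(C)C | intermediate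
24 | lactone 13,16-diol (C4 epimers) | OCC[C@]23C[C@@H](O)[C@@H](O[Si](C)(C)C(C)(C)C)C[C@H]2[C@@]4(C=C)OC(=O)C(C)[C@H]4[C@@H]3C(=O)OCC[Si](C)(C)C | intermediate
25 | 13-oxo-16-al (C4 epimers) | O=CC[C@]23CC(=O)[C@@H](O[Si](C)(C)C(C)(C)C)C[C@H]2[C@@]4(C=C)OC(=O)C(C)[C@H]4[C@@H]3C(=O)OCC[Si](C)(C)C | intermediate
26 | tetracyclic 13,16-diol, 16-OH cis to 13-OH (C4 epimers) | O[C@@H]1C[C@]23C[C@@]1(O)[C@@H](O[Si](C)(C)C(C)(C)C)C[C@H]2[C@@]4(C=C)OC(=O)C(C)[C@H]4[C@@H]3C(=O)OCC[Si](C)(C)C | intermediate
27 | 16-oxo-13-ol (C4 epimers) | O=C1C[C@]23C[C@@]1(O)[C@@H](O[Si](C)(C)C(C)(C)C)C[C@H]2[C@@]4(C=C)OC(=O)C(C)[C@H]4[C@@H]3C(=O)OCC[Si](C)(C)C | intermediate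
28 | 16-methylene-13-ol (C4 epimers) | C=C1C[C@]23C[C@@]1(O)[C@@H](O[Si](C)(C)C(C)(C)C)C[C@H]2[C@@]4(C=C)OC(=O)C(C)[C@H]4[C@@H]3C(=O)OCC[Si](C)(C)C | intermediate
29 | 13-O-TES ether (C4 epimers) | C=C1C[C@]23C[C@@]1(O[Si](CC)(CC)CC)[C@@H](O[Si](C)(C)C(C)(C)C)C[C@H]2[C@@]4(C=C)OC(=O)C(C)[C@H]4[C@@H]3C(=O)OCC[Si](C)(C)C | intermediate
30 | acrolein | C=CC=O | starting material
31 | aldol adduct, 1-hydroxyprop-2-enyl group on C4 cis to the C10 vinyl | C=C1C[C@]23C[C@@]1(O[Si](CC)(CC)CC)[C@@H](O[Si](C)(C)C(C)(C)C)C[C@H]2[C@@]4(C=C)OC(=O)[C@](C)([C@@H](O)C=C)[C@H]4[C@@H]3C(=O)OCC[Si](C)(C)C | intermediate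
32 | 12-O-TBS 13-O-TES TMSE ester of the target gibberellin | C=C1C[C@]23C[C@@]1(O[Si](CC)(CC)CC)[C@@H](O[Si](C)(C)C(C)(C)C)C[C@H]2[C@@]12C=C[C@H](O)[C@@](C)(C(=O)O1)[C@H]2[C@@H]3C(=O)OCC[Si](C)(C)C | intermediate
33 | TMSE ester of the target gibberellin | C=C1C[C@]23C[C@@]1(O)[C@@H](O)C[C@H]2[C@@]12C=C[C@H](O)[C@@](C)(C(=O)O1)[C@H]2[C@@H]3C(=O)OCC[Si](C)(C)C | intermediate
34 | target gibberellin: 12-hydroxygibberellic acid (3,12,13-triol, 1,16-diene, 19,10-lactone, free 7-acid; 12-OH cis to 13-OH) | C=C1C[C@]23C[C@@]1(O)[C@@H](O)C[C@H]2[C@@]12C=C[C@H](O)[C@@](C)(C(=O)O1)[C@H]2[C@@H]3C(=O)O | target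

**Step count and risks**
Total steps: 28. Longest linear sequence: 28 steps from cyclopentane-1,3-dione (fully linear; methyl vinyl ketone and acrolein enter in single steps).

Most likely to fail:

Step 15 (γ-oxidation of the enoate with CrO3 in the presence of three silyl ethers). The fallback sets out from 19 and comes back at 20. Radical allylic bromination of 19 (N-bromosuccinimide, AIBN, PhCF3, 80 °C) functionalises the only allylic CH2 and gives the 10-bromo enoate F1. Kornblum oxidation of F1 (AgBF4, DMSO, then Et3N) then delivers the 10-ketone 20 without any chromium oxidant.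

Step 21 (SmI2 pinacol closure next to an α-silyloxy ketone, which could suffer reductive C–O cleavage). The fallback sets out from 25 and comes back at 29, bypassing 26–28. Seyferth–Gilbert homologation of the aldehyde of 25 (dimethyl 1-diazo-2-oxopropylphosphonate, K2CO3, MeOH, 0 °C, short) gives the alkynyl ketone F2. Nickel-catalysed reductive alkyne–ketone cyclisation of F2 (Ni(cod)2, PBu3, Et3SiH, THF) forms the C13–C16 bond through an oxanickelacycle, not a ketyl, and gives the exo-methylene 13-O-TES ether 29 directly.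

Step 25 (lithium-enolate aldol: competing deprotonation at C6, retro-aldol or 1,4-addition to acrolein). The fallback sets out from 29 and comes back at 31. The lactone is deprotonated as before and trapped with Me3SiCl to give the silyl ketene acetal F3, whose regiochemistry can be checked before the coupling. A Mukaiyama aldol of F3 with acrolein (BF3·OEt2, CH2Cl2, −78 °C) then forms the same C3–C4 bond under non-basic conditions and gives 31.

**Further compounds**
F1 | step 15 | 10-bromo TMSE 5-ene-6-carboxylate (C10 epimer mixture) | CC[Si](CC)(CC)OCC[C@]23C[C@@H](O[Si](CC)(CC)CC)[C@@H](O[Si](C)(C)C(C)(C)C)C[C@H]2C(Br)C=C3C(=O)OCC[Si](C)(C)C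
F2 | step 21 | 13-oxo lactone bearing a C8 propargyl group (alkynyl ketone; C4 epimers) | C#CC[C@]23CC(=O)[C@@H](O[Si](C)(C)C(C)(C)C)C[C@H]2[C@@]4(C=C)OC(=O)C(C)[C@H]4[C@@H]3C(=O)OCC[Si](C)(C)C
F3 | step 25 | trimethylsilyl ketene acetal of lactone 29 | C=C1C[C@]23C[C@@]1(O[Si](CC)(CC)CC)[C@@H](O[Si](C)(C)C(C)(C)C)C[C@H]2[C@@]4(C=C)OC(O[Si](C)(C)C)=C(C)[C@H]4[C@@H]3C(=O)OCC[Si](C)(C)C
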